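**Retrosynthetic overview**
1. Target 13 comes from its 2'-O-TIPS ether 12 by desilylation, so the B-ring phenol is unmasked last.
2. O1 and the 6-OH are para to each other, so the A ring is treated as a latent p-benzoquinone. The pyranone ring (C4–C4a and O1–C2) is closed in one operation from quinone 5 and ynal 10 by a proposed photo-hydroacylation/6-endo oxa-Michael annulation.
3. Quinone 5 comes from 2,3,6-trimethoxyphenol 4, made from 1,2,4-trimethoxybenzene 1 by directed ortho-metalation and oxidation.
4. Ynal 10 comes from 2-hydroxy-6-methoxybenzaldehyde 6 by silylation, Corey–Fuchs olefination and formylation.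
5. Ring order: rings A and B are bought as arenes; ring C (the pyranone) is formed in the penultimate step.

Assumption: the SMILES has no stereocentre and the C2–C1' axis is not configurationally stable, so the target is achiral and no stereocontrol is needed; 1 and 6 are taken as commercial.

**Route**

Step 1
Reactants: 1 1,2,4-trimethoxybenzene
Product: 4 2,3,6-trimethoxyphenol, via aryllithium 2 (not isolated), via arylboronate 3 (not isolated)
Conditions: n-BuLi (1.1 equiv), THF, 0 °C to rt; B(OMe)3 (1.3 equiv), −78 °C to rt; 30% aq. H2O2, 0 °C to rt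
Reagents that add atoms: hydrogen peroxide (OO)
Why: Directed ortho-metalation lithiates C3–H of 1 selectively because it lies between two methoxy groups, and borylation followed by peroxide oxidation of the C–B bond converts that position into the phenol without touching the methyl ethers.

Step 2
Reactants: 4 2,3,6-trimethoxyphenol
Product: 5 2,3,5-trimethoxy-1,4-benzoquinone
Conditions: salcomine [Co(salen)] (5 mol%), O2 (1 atm), MeCN, rt
Reagents that add atoms: dioxygen (O=O)
Why: Co(salen)-catalysed aerobic phenol oxidation (the reaction that turns 2,3,6-trimethylphenol into trimethylbenzoquinone) oxygenates the free para position of a phenol whose two ortho positions are blocked, giving the p-quinone.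

Step 3
Reactants: 6 2-hydroxy-6-methoxybenzaldehyde
Product: 7 2-methoxy-6-[(triisopropylsilyl)oxy]benzaldehyde
Conditions: TIPSOTf (1.2 equiv), 2,6-lutidine (1.5 equiv), CH2Cl2, 0 °C
Reagents that add atoms: triisopropylsilyl triflate (CC(C)[Si](C(C)C)(C(C)C)OS(=O)(=O)C(F)(F)F)
Why: Silyl ether protection of the hydrogen-bonded phenol with a silyl triflate; TIPS is chosen because it has no weak C–H bond for the later photochemical step, tolerates n-BuLi at −78 °C and is removed by fluoride.

Step 4
Reactants: 7 2-methoxy-6-[(triisopropylsilyl)oxy]benzaldehyde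
Product: 8 {[2-(2,2-dibromoethenyl)-3-methoxyphenyl]oxy}triisopropylsilane
Conditions: CBr4 (2 equiv), PPh3 (4 equiv), CH2Cl2, 0 °C
Reagents that add atoms: carbon tetrabromide (BrC(Br)(Br)Br)
Why: Corey–Fuchs dibromoolefination (Wittig reaction of Ph3P=CBr2 made in the flask), which tolerates aryl silyl ethers and ortho,ortho'-disubstituted benzaldehydes.

Step 5
Reactants: 8 {[2-(2,2-dibromoethenyl)-3-methoxyphenyl]oxy}triisopropylsilane
Product: 10 3-{2-methoxy-6-[(triisopropylsilyl)oxy]phenyl}prop-2-ynal, via lithium acetylide 9 (not isolated)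
Conditions: n-BuLi (2.1 equiv), THF, −78 °C; DMF (3 equiv), −78 to 0 °C; reverse quench into aq. KH2PO4/MTBE
Reagents that add atoms: N,N-dimethylformamide (CN(C)C=O)
Why: Second stage of the Corey–Fuchs sequence, in which Br/Li exchange and Fritsch–Buttenberg–Wiechell rearrangement give the lithium acetylide that DMF formylates, while the buffered reverse quench keeps liberated Me2NH from adding to the ynal.

Step 6
Reactants: 5 2,3,5-trimethoxy-1,4-benzoquinone (1.5 equiv); 10 3-{2-methoxy-6-[(triisopropylsilyl)oxy]phenyl}prop-2-ynal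
Product: 12 6-hydroxy-5,7,8-trimethoxy-2-{2-methoxy-6-[(triisopropylsilyl)oxy]phenyl}-4H-chromen-4-one, via acylhydroquinone ynone 11 (not isolated)
Conditions: hν (450 nm LEDs), PhCF3 (0.05 M), argon, 20 °C; then DMAP (0.2 equiv), 40 °C, dark
Reagents that add atoms: none
Why: Proposed new method: a photo-hydroacylation/oxa-Michael annulation of a quinone with an ynal, in which blue light excites only quinone 5, its triplet abstracts the formyl hydrogen of 10 to give a semiquinone/alkynoyl radical pair (the alkynoyl radical cannot lose CO because that would give an sp radical, and its alkyne is shielded by the 2,6-disubstituted aryl), the acyl radical adds to the only unsubstituted carbon (C6) of 5, back hydrogen transfer from the semiquinone and enolisation give the hydrogen-bonded acylhydroquinone 11, and DMAP then adds to the ynone β-carbon and is displaced by the single ortho hydroxyl in a 6-endo sense, so that the second quinone oxygen is left as the free 6-OH with no protecting group and no regiochemical choice; the closest known reaction types are the photo-Friedel–Crafts (Klinger-type) acylation of 1,4-quinones with simple aldehydes and the nucleophile-catalysed 6-endo cyclisation of o-hydroxyaryl ynones, neither of which has been shown with an ynal, with a trialkoxyquinone or as a one-pot flavone annulation.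

Step 7
Reactants: 12 6-hydroxy-5,7,8-trimethoxy-2-{2-methoxy-6-[(triisopropylsilyl)oxy]phenyl}-4H-chromen-4-one
Product: 13 6,2'-dihydroxy-5,7,8,6'-tetramethoxyflavone
Conditions: TBAF (1.2 equiv), AcOH (1.2 equiv), THF, 0 °C
Reagents that add atoms: none
Why: Fluoride-mediated desilylation of the aryl silyl ether driven by Si–F bond formation, buffered with acetic acid so that the pyranone, the four methyl ethers and the two free phenols are untouched.

**Compound list**
1 | 1,2,4-trimethoxybenzene | COc1ccc(OC)c(OC)c1 | starting material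
2 | aryllithium: (2,3,6-trimethoxyphenyl)lithium, formed in the flask | [Li]c1c(OC)ccc(OC)c1OC | intermediate
3 | arylboronate: dimethyl (2,3,6-trimethoxyphenyl)boronate, formed in the flask | COB(OC)c1c(OC)ccc(OC)c1OC | intermediate
4 | 2,3,6-trimethoxyphenol | COc1ccc(OC)c(OC)c1O | intermediate
5 | 2,3,5-trimethoxy-1,4-benzoquinone (2,3,5-trimethoxycyclohexa-2,5-diene-1,4-dione) | COC1=CC(=O)C(OC)=C(OC)C1=O | intermediate
6 | 2-hydroxy-6-methoxybenzaldehyde | COc1cccc(O)c1C=O | starting material
7 | 2-methoxy-6-[(triisopropylsilyl)oxy]benzaldehyde | COc1cccc(O[Si](C(C)C)(C(C)C)C(C)C)c1C=O | intermediate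
8 | {[2-(2,2-dibromoethenyl)-3-methoxyphenyl]oxy}triisopropylsilane | COc1cccc(O[Si](C(C)C)(C(C)C)C(C)C)c1C=C(Br)Br | intermediate
9 | lithium acetylide: lithium {2-methoxy-6-[(triisopropylsilyl)oxy]phenyl}acetylide, formed in the flask | COc1cccc(O[Si](C(C)C)(C(C)C)C(C)C)c1C#C[Li] | intermediate
10 | 3-{2-methoxy-6-[(triisopropylsilyl)oxy]phenyl}prop-2-ynal | COc1cccc(O[Si](C(C)C)(C(C)C)C(C)C)c1C#CC=O | intermediate
11 | acylhydroquinone ynone: 1-(2,5-dihydroxy-3,4,6-trimethoxyphenyl)-3-{2-methoxy-6-[(triisopropylsilyl)oxy]phenyl}prop-2-yn-1-one, formed in the flask | COc1cccc(O[Si](C(C)C)(C(C)C)C(C)C)c1C#CC(=O)c1c(O)c(OC)c(OC)c(O)c1OC | intermediate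
12 | 6-hydroxy-5,7,8-trimethoxy-2-{2-methoxy-6-[(triisopropylsilyl)oxy]phenyl}-4H-chromen-4-one | COc1cccc(O[Si](C(C)C)(C(C)C)C(C)C)c1-c1cc(=O)c2c(OC)c(O)c(OC)c(OC)c2o1 | intermediate
13 | 6,2'-dihydroxy-5,7,8,6'-tetramethoxyflavone (achiral) | COc1cccc(O)c1-c1cc(=O)c2c(OC)c(O)c(OC)c(OC)c2o1 | target

**Totals**
Total step count: 7.
Longest linear sequence: 5 steps (6 → 7 → 8 → 10 → 12 → 13).

**Three steps most likely to fail**

Step 6 (the proposed new step). Possible failures:
- the trialkoxyquinone triplet may abstract hydrogen too slowly;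
- the acyl radical may end up on oxygen (hydroquinone mono-ynoate);
- the quinone carbonyl may undergo Paternò–Büchi addition to the alkyne;
- the excited quinone may oxidise the electron-rich B ring by electron transfer;
- the ynone may close 5-exo to an aurone.

The fallback uses known chemistry, sets out from 5 (and uses 10) and comes back at 11. Quinone 5 is reduced with Na2S2O4 (EtOAc/water) to 2,3,5-trimethoxybenzene-1,4-diol F1, which is protected with MOMCl/i-Pr2NEt as 2,3,5-trimethoxy-1,4-bis(methoxymethoxy)benzene F2. n-BuLi (THF, −78 to 0 °C) removes the single ring hydrogen, flanked by OMOM and OMe, to give [2,4,5-trimethoxy-3,6-bis(methoxymethoxy)phenyl]lithium F3. This adds 1,2 to ynal 10 at −78 °C to give racemic 1-[2,4,5-trimethoxy-3,6-bis(methoxymethoxy)phenyl]-3-{2-methoxy-6-[(triisopropylsilyl)oxy]phenyl}prop-2-yn-1-ol F4, whose stereocentre is removed at once by MnO2 oxidation to 1-[2,4,5-trimethoxy-3,6-bis(methoxymethoxy)phenyl]-3-{2-methoxy-6-[(triisopropylsilyl)oxy]phenyl}prop-2-yn-1-one F5. HCl in MeOH (0 °C to rt) cleaves both MOM ethers to give 11, which is cyclised with DMAP to 12 as in the second half of step 6. If the acid also removes the TIPS group, the cyclisation delivers 13 directly.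

Step 5. The ynal may be lost to conjugate addition of Me2NH during the quench, or the formylation of the hindered acetylide may be incomplete. The fallback sets out from 8 and comes back at 10. Acetylide 9, generated as before, is trapped with paraformaldehyde to give 3-{2-methoxy-6-[(triisopropylsilyl)oxy]phenyl}prop-2-yn-1-ol F6, which is oxidised with MnO2 (CH2Cl2, rt) or Dess–Martin periodinane to 10. No amine is ever present, and the stable alcohol can be stored.

Step 2. The cobalt-catalysed oxidation may give para C–C coupling (diphenoquinone) or over-oxidation of the electron-rich phenol. The fallback sets out from 4 and comes back at 5 by the classical azo route. Phenol 4 is coupled in aqueous NaOH at 0 °C, para to the phenoxide, with diazotised sulfanilic acid to give 4-[(E)-(4-hydroxy-2,3,5-trimethoxyphenyl)diazenyl]benzenesulfonic acid F7. Na2S2O4 (water, 50 °C) cleaves the azo bond to 4-amino-2,3,6-trimethoxyphenol F8, and FeCl3 in dilute HCl oxidises this to the quinone imine, which hydrolyses to 5.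

**Further compounds**
F1 | step 6 | 2,3,5-trimethoxybenzene-1,4-diol | COc1cc(O)c(OC)c(OC)c1O
F2 | step 6 | 2,3,5-trimethoxy-1,4-bis(methoxymethoxy)benzene | COCOc1cc(OC)c(OCOC)c(OC)c1OC
F3 | step 6 | [2,4,5-trimethoxy-3,6-bis(methoxymethoxy)phenyl]lithium | [Li]c1c(OC)c(OCOC)c(OC)c(OC)c1OCOC
F4 | step 6 | rac-1-[2,4,5-trimethoxy-3,6-bis(methoxymethoxy)phenyl]-3-{2-methoxy-6-[(triisopropylsilyl)oxy]phenyl}prop-2-yn-1-ol (racemic, stereocentre not defined) | COCOc1c(OC)c(OC)c(OCOC)c(OC)c1C(O)C#Cc1c(OC)cccc1O[Si](C(C)C)(C(C)C)C(C)C
F5 | step 6 | 1-[2,4,5-trimethoxy-3,6-bis(methoxymethoxy)phenyl]-3-{2-methoxy-6-[(triisopropylsilyl)oxy]phenyl}prop-2-yn-1-one | COCOc1c(OC)c(OC)c(OCOC)c(OC)c1C(=O)C#Cc1c(OC)cccc1O[Si](C(C)C)(C(C)C)C(C)C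
F6 | step 5 | 3-{2-methoxy-6-[(triisopropylsilyl)oxy]phenyl}prop-2-yn-1-ol | COc1cccc(O[Si](C(C)C)(C(C)C)C(C)C)c1C#CCO
F7 | step 2 | 4-[(E)-(4-hydroxy-2,3,5-trimethoxyphenyl)diazenyl]benzenesulfonic acid | COc1cc(/N=N/c2ccc(S(=O)(=O)O)cc2)c(OC)c(OC)c1O
F8 | step 2 | 4-amino-2,3,6-trimethoxyphenol | COc1cc(N)c(OC)c(OC)c1O
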